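The six-membered ring of the target holds its tertiary chloride carbon C1 in a 1,3-relationship to the bromine-bearing C3 across the C2 methylene. With C3 read as a carbonyl, this C1–C2–C3 triad is a β-chloro ketone, the imprint of an oxidatively opened cyclopropanol. Everything rests on that disconnection. In one anodic, manganese-mediated operation a bicyclo[3.1.0]hexan-1-ol loses the bond shared by its three- and five-membered rings, the cyclohexanone appears, and the tertiary C1 radical takes chlorine anti to the neighbouring C6 silyloxy group. The precursor is a 5-methylbicyclo[3.1.0]hexan-1-ol with a silyloxy group at C4 and a silyloxymethyl group at C2 (bicycle numbering), built from 2-methylcyclopentane-1,3-dione and formaldehyde.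

Key step: step 8

Remark: in the Why lines the cyclohexane atoms carry the target numbering (C1: Me, Cl; C3: Me, Br; C4: chloroethenyl; C6: Br); cyclopentane intermediates are numbered as named.
Remark: both ring-fusion centres of cyclopropanol 11 are erased when the ring opens, so 11 is built as the diastereomer that the ketone reduction should deliver by itself (cyclopropane CH2 cis to the C4 silyloxy group); only C2 and C4 of the bicycle reach the target.
Assumption: the (S)-oxazaborolidine is taken to give the 3R carbinol by the usual large/small model.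

Step 1
Reactants: 1 2-methylcyclopentane-1,3-dione; 2 formaldehyde
Product: 3 2-(hydroxymethyl)-2-methylcyclopentane-1,3-dione
Conditions: aq. HCHO (37%), Et3N (cat.), THF–H2O, rt
Reagents that add atoms: none
Why: Aldol hydroxymethylation of the enolised dione: C-alkylation at the doubly activated C2 gives the quaternary, non-stereogenic carbon and leaves two equivalent carbonyl groups for the later desymmetrisation.

Step 2
Reactants: 3 2-(hydroxymethyl)-2-methylcyclopentane-1,3-dione
Product: 5 2-(iodomethyl)-2-methylcyclopentane-1,3-dione, via neopentyl triflate 4 (not isolated)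
Conditions: Tf2O, pyridine, CH2Cl2, −20 °C; then NaI, acetone, rt → 50 °C
Reagents that add atoms: sodium iodide, [Na+].[I-]
Why: O-sulfonylation followed by Finkelstein-type SN2 displacement: the primary triflate is reactive enough for iodide to enter at the neopentyl-type carbon under non-basic conditions, which avoids retro-aldol loss of formaldehyde, and the adjacent quaternary carbon offers no hydrogen for elimination.

Step 3
Reactants: 5 2-(iodomethyl)-2-methylcyclopentane-1,3-dione
Product: 6 (2R,3R)-3-hydroxy-2-(iodomethyl)-2-methylcyclopentan-1-one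
Conditions: (S)-2-methyl-CBS-oxazaborolidine (20 mol %), BH3·SMe2 (0.6 equiv), THF, −30 °C
Reagents that add atoms: none
Why: Corey–Bakshi–Shibata reduction used as a desymmetrisation: the oxazaborolidine–borane complex reads the quaternary carbon as the large and the ring CH2 as the small flank to set the 3R carbinol, and hydride should enter on the methyl face so that the hydroxyl ends cis to the iodomethyl group (2R); substoichiometric borane stops the reaction at the hydroxy ketone.

Step 4
Reactants: 6 (2R,3R)-3-hydroxy-2-(iodomethyl)-2-methylcyclopentan-1-one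
Product: 7 (2R,3R)-3-[(tert-butyldimethylsilyl)oxy]-2-(iodomethyl)-2-methylcyclopentan-1-one
Conditions: TBSCl, imidazole, DMF, rt → 40 °C
Reagents that add atoms: tert-butyldimethylsilyl chloride, CC(C)(C)[Si](C)(C)Cl
Why: Silyl ether formation on the secondary alcohol; the bulky group shields its ring face in steps 5 and 8 and stays on until the fluoride step.

Step 5
Reactants: 7 (2R,3R)-3-[(tert-butyldimethylsilyl)oxy]-2-(iodomethyl)-2-methylcyclopentan-1-one; 2 formaldehyde
Product: 9 (2R,3R,5S)-3-[(tert-butyldimethylsilyl)oxy]-5-(hydroxymethyl)-2-(iodomethyl)-2-methylcyclopentan-1-one, via trimethylsilyl enol ether 8 (not isolated)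
Conditions: TMSOTf, Et3N, CH2Cl2, 0 °C; then aq. HCHO (37%), Yb(OTf)3 (10 mol %), THF, rt
Reagents that add atoms: none
Why: Mukaiyama aldol reaction with aqueous formaldehyde under water-tolerant Lewis acid catalysis: the ketone can enolise only toward C5, and formaldehyde should add to the enol ether on the face opposite both the C3 silyloxy and the C2 iodomethyl groups, which sets 5S (hydroxymethyl trans to the silyloxy group) without base that could epimerise it.

Step 6
Reactants: 9 (2R,3R,5S)-3-[(tert-butyldimethylsilyl)oxy]-5-(hydroxymethyl)-2-(iodomethyl)-2-methylcyclopentan-1-one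
Product: 10 (2R,3R,5S)-3-[(tert-butyldimethylsilyl)oxy]-5-{[(tert-butyldimethylsilyl)oxy]methyl}-2-(iodomethyl)-2-methylcyclopentan-1-one
Conditions: TBSCl, imidazole, CH2Cl2, 0 °C → rt
Reagents that add atoms: tert-butyldimethylsilyl chloride, CC(C)(C)[Si](C)(C)Cl
Why: Silyl ether formation on the primary alcohol under mild conditions that should not dehydrate the β-hydroxy ketone; a free hydroxyl would quench the organosamarium of step 7.

Step 7
Reactants: 10 (2R,3R,5S)-3-[(tert-butyldimethylsilyl)oxy]-5-{[(tert-butyldimethylsilyl)oxy]methyl}-2-(iodomethyl)-2-methylcyclopentan-1-one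
Product: 11 (1R,2S,4R,5R)-4-[(tert-butyldimethylsilyl)oxy]-2-{[(tert-butyldimethylsilyl)oxy]methyl}-5-methylbicyclo[3.1.0]hexan-1-ol
Conditions: SmI2 (2.5 equiv), HMPA, THF, −78 → 0 °C
Reagents that add atoms: none
Why: Intramolecular Barbier reaction (3-exo closure): divalent samarium with HMPA reduces the carbon–iodine bond rapidly to the organosamarium, a homoenolate that closes onto the adjacent ketone to the cis-fused cyclopropanolate, so the cyclopropane CH2 lies on the face of the former iodomethyl group (1R,5R) while C2 and C4 are untouched.

Step 8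
Reactants: 11 (1R,2S,4R,5R)-4-[(tert-butyldimethylsilyl)oxy]-2-{[(tert-butyldimethylsilyl)oxy]methyl}-5-methylbicyclo[3.1.0]hexan-1-ol
Product: 12 (3R,4R,6S)-4-[(tert-butyldimethylsilyl)oxy]-6-{[(tert-butyldimethylsilyl)oxy]methyl}-3-chloro-3-methylcyclohexan-1-one
Conditions: MnCl2·4H2O (10 mol %), MgCl2 (5 equiv), LiClO4, MeCN–AcOH (7:1), graphite anode, Pt cathode, undivided cell, constant current, rt
Reagents that add atoms: magnesium chloride, [Mg+2].[Cl-].[Cl-]
Why: Anodically formed trivalent manganese chloride turns the cyclopropanol O–H into an alkoxy radical, which undergoes β-scission of the strained bond shared by both rings; the closest known reaction type is the manganese-catalysed electrochemical deconstructive chlorination of cyclopropanols and cyclobutanols, with the FeCl3 ring expansion of 1-siloxybicycloalkanes to β-chloro cycloalkanones as its chemical counterpart. The six-membered ring is not closed by a cyclisation but arises by one-carbon ring expansion, the former cyclopropane CH2 becoming C2 between the new ketone C3 and the radical centre C1. The planar tertiary C1 radical then takes chlorine from a second trivalent manganese chloride, and the new stereocentre is controlled by the vicinal C6 silyloxy group, which blocks its own face so that chlorine should enter trans to it. The step needs scission of the internal rather than the external cyclopropane bond, which the methyl group secures because the internal cleavage gives a tertiary radical and the external one a primary radical. The medium contains no base, so the β-chloro ketone and the C4 centre next to the carbonyl should neither eliminate nor epimerise, and the substrate carries no alkene or oxidisable ether that the chlorinating medium could attack.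

Step 9
Reactants: 12 (3R,4R,6S)-4-[(tert-butyldimethylsilyl)oxy]-6-{[(tert-butyldimethylsilyl)oxy]methyl}-3-chloro-3-methylcyclohexan-1-one
Product: 13 (1S,2S,4R,5R)-4-[(tert-butyldimethylsilyl)oxy]-2-{[(tert-butyldimethylsilyl)oxy]methyl}-5-chloro-5-methyl-1-[(trimethylsilyl)methyl]cyclohexan-1-ol
Conditions: TMSCH2Li, CeCl3, THF, −78 °C
Reagents that add atoms: (trimethylsilyl)methyllithium, [Li]C[Si](C)(C)C
Why: Organocerium 1,2-addition (first stage of a Peterson olefination): the weakly basic (trimethylsilyl)methylcerium reagent adds to the enolisable β-chloro ketone at −78 °C without loss of HCl or epimerisation at C4, most likely from the equatorial side away from the axial C1 chlorine, and the carbinol centre it creates disappears in step 10.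

Step 10
Reactants: 13 (1S,2S,4R,5R)-4-[(tert-butyldimethylsilyl)oxy]-2-{[(tert-butyldimethylsilyl)oxy]methyl}-5-chloro-5-methyl-1-[(trimethylsilyl)methyl]cyclohexan-1-ol
Product: 14 (1R,2R,5R)-2-chloro-5-(hydroxymethyl)-2-methyl-4-methylidenecyclohexan-1-ol
Conditions: aq. HF (48%), MeCN, 0 °C → rt
Reagents that add atoms: none
Why: Acid-mediated Peterson elimination with concurrent desilylation: protonation of the tertiary hydroxyl and loss of the β-silyl group gives the exocyclic alkene regiospecifically, while HF removes both silyl ethers and should not ionise the inductively deactivated tertiary chloride.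

Step 11
Reactants: 14 (1R,2R,5R)-2-chloro-5-(hydroxymethyl)-2-methyl-4-methylidenecyclohexan-1-ol
Product: 15 (1R,4R,5R)-4-chloro-5-hydroxy-4-methyl-2-methylidenecyclohexane-1-carbaldehyde
Conditions: TEMPO (cat.), PhI(OAc)2, CH2Cl2, rt
Reagents that add atoms: none
Why: Oxoammonium (TEMPO) oxidation: the primary alcohol is oxidised much faster than the hindered secondary C6 hydroxyl, the conditions are mild enough to leave the β,γ-unsaturated aldehyde unconjugated with C4 intact, and the trans-disposed C6 hydroxyl cannot close a lactol.

Step 12
Reactants: 15 (1R,4R,5R)-4-chloro-5-hydroxy-4-methyl-2-methylidenecyclohexane-1-carbaldehyde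
Product: 16 (1R,2R,5S)-2-chloro-5-[(E)-2-chloroethenyl]-2-methyl-4-methylidenecyclohexan-1-ol
Conditions: CrCl2 (8 equiv), CHCl3 (3 equiv), THF, 65 °C
Reagents that add atoms: chloroform, ClC(Cl)Cl
Why: Takai olefination: the geminal dichromium reagent formed from chloroform and CrCl2 adds to the freshly prepared aldehyde and eliminates to the E-chloroalkene; the reagent is not basic, so the C4 centre, the free hydroxyl and the tertiary chloride should be tolerated.

Step 13
Reactants: 16 (1R,2R,5S)-2-chloro-5-[(E)-2-chloroethenyl]-2-methyl-4-methylidenecyclohexan-1-ol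
Product: 18 (1R,2S,4S)-2-bromo-1-chloro-4-[(E)-2-chloroethenyl]-1-methyl-5-methylidenecyclohexane, via C6 triflate 17 (not isolated)
Conditions: Tf2O, pyridine, CH2Cl2, −40 °C; then Bu4NBr, toluene, −20 °C → rt
Reagents that add atoms: tetrabutylammonium bromide, CCCC[N+](CCCC)(CCCC)CCCC.[Br-]
Why: Sulfonylation followed by SN2 displacement with inversion: the C6 triflate is displaced by soluble bromide at low temperature from the face opposite to the oxygen, turning C6 from R (oxygen) to S (bromine, cis to the C1 chlorine); the electron-withdrawing β-chlorine suppresses ionisation and skeletal shifts, and chlorine is a weak neighbouring group that should not impose retention.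

Step 14
Reactants: 18 (1R,2S,4S)-2-bromo-1-chloro-4-[(E)-2-chloroethenyl]-1-methyl-5-methylidenecyclohexane
Product: 19 (1R,2S,4S,5R)-1,4-dibromo-5-chloro-2-[(E)-2-chloroethenyl]-1,5-dimethylcyclohexane
Conditions: Co(acac)2 (cat.), t-BuOOH, Et3SiH, TsBr, n-PrOH, rt
Reagents that add atoms: p-toluenesulfonyl bromide, Cc1ccc(cc1)S(=O)(=O)Br
Why: Markovnikov radical hydrobromination by metal-hydride hydrogen atom transfer: the cobalt hydride gives a hydrogen atom to the terminal carbon of the 1,1-disubstituted alkene only, and the tertiary C3 radical should take bromine from the sulfonyl bromide on the equatorial side, away from the axial C1 chlorine and trans to the C4 side chain (3R in target numbering), with no cation that could rearrange and no reaction at the less reactive chloroalkene.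

Compound list
1 | 2-methylcyclopentane-1,3-dione | CC1C(=O)CCC1=O | starting material
2 | formaldehyde | C=O | starting material
3 | 2-(hydroxymethyl)-2-methylcyclopentane-1,3-dione | CC1(CO)C(=O)CCC1=O | intermediate
4 | (1-methyl-2,5-dioxocyclopentyl)methyl trifluoromethanesulfonate | CC1(COS(=O)(=O)C(F)(F)F)C(=O)CCC1=O | intermediate
5 | 2-(iodomethyl)-2-methylcyclopentane-1,3-dione | CC1(CI)C(=O)CCC1=O | intermediate
6 | (2R,3R)-3-hydroxy-2-(iodomethyl)-2-methylcyclopentan-1-one | O=C1CC[C@@H](O)[C@@]1(C)CI | intermediate
7 | (2R,3R)-3-[(tert-butyldimethylsilyl)oxy]-2-(iodomethyl)-2-methylcyclopentan-1-one | O=C1CC[C@@H](O[Si](C)(C)C(C)(C)C)[C@@]1(C)CI | intermediate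
8 | tert-butyl{[(1R,2R)-2-(iodomethyl)-2-methyl-3-[(trimethylsilyl)oxy]cyclopent-3-en-1-yl]oxy}dimethylsilane | C[Si](C)(C)OC1=CC[C@@H](O[Si](C)(C)C(C)(C)C)[C@@]1(C)CI | intermediate
9 | (2R,3R,5S)-3-[(tert-butyldimethylsilyl)oxy]-5-(hydroxymethyl)-2-(iodomethyl)-2-methylcyclopentan-1-one | O=C1[C@H](CO)C[C@@H](O[Si](C)(C)C(C)(C)C)[C@@]1(C)CI | intermediate
10 | (2R,3R,5S)-3-[(tert-butyldimethylsilyl)oxy]-5-{[(tert-butyldimethylsilyl)oxy]methyl}-2-(iodomethyl)-2-methylcyclopentan-1-one | O=C1[C@H](CO[Si](C)(C)C(C)(C)C)C[C@@H](O[Si](C)(C)C(C)(C)C)[C@@]1(C)CI | intermediate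
11 | (1R,2S,4R,5R)-4-[(tert-butyldimethylsilyl)oxy]-2-{[(tert-butyldimethylsilyl)oxy]methyl}-5-methylbicyclo[3.1.0]hexan-1-ol | C[C@]12C[C@@]1(O)[C@H](CO[Si](C)(C)C(C)(C)C)C[C@H]2O[Si](C)(C)C(C)(C)C | intermediate
12 | (3R,4R,6S)-4-[(tert-butyldimethylsilyl)oxy]-6-{[(tert-butyldimethylsilyl)oxy]methyl}-3-chloro-3-methylcyclohexan-1-one | C[C@@]1(Cl)CC(=O)[C@H](CO[Si](C)(C)C(C)(C)C)C[C@H]1O[Si](C)(C)C(C)(C)C | intermediate
13 | (1S,2S,4R,5R)-4-[(tert-butyldimethylsilyl)oxy]-2-{[(tert-butyldimethylsilyl)oxy]methyl}-5-chloro-5-methyl-1-[(trimethylsilyl)methyl]cyclohexan-1-ol | C[C@@]1(Cl)C[C@@](O)(C[Si](C)(C)C)[C@H](CO[Si](C)(C)C(C)(C)C)C[C@H]1O[Si](C)(C)C(C)(C)C | intermediate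
14 | (1R,2R,5R)-2-chloro-5-(hydroxymethyl)-2-methyl-4-methylidenecyclohexan-1-ol | C[C@@]1(Cl)CC(=C)[C@H](CO)C[C@H]1O | intermediate
15 | (1R,4R,5R)-4-chloro-5-hydroxy-4-methyl-2-methylidenecyclohexane-1-carbaldehyde | C[C@@]1(Cl)CC(=C)[C@H](C=O)C[C@H]1O | intermediate
16 | (1R,2R,5S)-2-chloro-5-[(E)-2-chloroethenyl]-2-methyl-4-methylidenecyclohexan-1-ol | C[C@@]1(Cl)CC(=C)[C@H](/C=C/Cl)C[C@H]1O | intermediate
17 | (1R,2R,5S)-2-chloro-5-[(E)-2-chloroethenyl]-2-methyl-4-methylidenecyclohexyl trifluoromethanesulfonate | C[C@@]1(Cl)CC(=C)[C@H](/C=C/Cl)C[C@H]1OS(=O)(=O)C(F)(F)F | intermediate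
18 | (1R,2S,4S)-2-bromo-1-chloro-4-[(E)-2-chloroethenyl]-1-methyl-5-methylidenecyclohexane | C[C@@]1(Cl)CC(=C)[C@H](/C=C/Cl)C[C@@H]1Br | intermediate
19 | (1R,2S,4S,5R)-1,4-dibromo-5-chloro-2-[(E)-2-chloroethenyl]-1,5-dimethylcyclohexane | C[C@@]1(Cl)C[C@@](C)(Br)[C@H](/C=C/Cl)C[C@@H]1Br | target

Total step count: 14. Longest linear sequence: 14 steps (1 to 19).

Steps most likely to fail

Step 13. Backside attack at C6 has to pass the fully substituted C1, so displacement may be slower than E2 loss of triflate toward C5 or than chlorine-assisted ionisation, which would return the bromide with retention. The fallback sets out from 16 and replaces sulfonate chemistry by neutral phosphorus activation (Appel reaction). CBr4 and tri-n-octylphosphine in toluene at 70 °C should convert 16 into {[(1R,2R,5S)-2-chloro-5-[(E)-2-chloroethenyl]-2-methyl-4-methylidenecyclohexyl]oxy}trioctylphosphonium bromide F1. Its ion pair should collapse by SN2 with inversion, driven by phosphine oxide formation and without a free sulfonate or added base. The route is rejoined at 18.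

Step 8. The silyl ethers may be cleaved in the chloride and acetic acid electrolyte, the anode may chlorinate or over-oxidise the product, or chlorine transfer may show poor facial selectivity. The fallback sets out from 11 and caps the cyclopropanol (TMSCl, Et3N, CH2Cl2) as (1R,2S,4R,5R)-4-[(tert-butyldimethylsilyl)oxy]-2-{[(tert-butyldimethylsilyl)oxy]methyl}-5-methyl-1-[(trimethylsilyl)oxy]bicyclo[3.1.0]hexane F2. Oxidation with FeCl3 and pyridine in DMF at 0 °C follows: stoichiometric trivalent iron opens the siloxycyclopropane to the same β-keto radical and hands over chlorine in a buffered medium without electrolysis. The route is rejoined at 12.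

Step 14. The cobalt hydride may isomerise the exocyclic alkene into conjugation with the chloroalkene or simply reduce it, and bromine transfer to the C3 radical may not discriminate the two faces well. The fallback sets out from 18 and adds anhydrous HBr in CH2Cl2 at −78 °C. This polar Markovnikov addition runs through the tertiary C3 ion pair, which should also collapse on the face away from the axial C1 chlorine, while the electron-poor chloroalkene is not protonated. The route is rejoined at 19 and no new compound is made.

Further compounds
F1 | step 13 | {[(1R,2R,5S)-2-chloro-5-[(E)-2-chloroethenyl]-2-methyl-4-methylidenecyclohexyl]oxy}trioctylphosphonium bromide | C[C@@]1(Cl)CC(=C)[C@H](/C=C/Cl)C[C@H]1O[P+](CCCCCCCC)(CCCCCCCC)CCCCCCCC.[Br-]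
F2 | step 8 | (1R,2S,4R,5R)-4-[(tert-butyldimethylsilyl)oxy]-2-{[(tert-butyldimethylsilyl)oxy]methyl}-5-methyl-1-[(trimethylsilyl)oxy]bicyclo[3.1.0]hexane | C[C@]12C[C@@]1(O[Si](C)(C)C)[C@H](CO[Si](C)(C)C(C)(C)C)C[C@H]2O[Si](C)(C)C(C)(C)C
F0 | step 14 | none | none
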